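Remark on the chemistry: (2S)-naringenin 1 is assumed to be available in high enantiomeric purity (commercial material, enriched by chiral chromatography if needed), because the route preserves C2 and never creates it.

## Analysis of the target

Target 10 is a flavanone: benzo ring A (C4a to C8a) is fused to the dihydropyranone ring C (O1, C2, C3, C4), and C2 carries the aryl ring B. Ring A bears hydroxyls at C5 and C7 with a prenyl group at C6 between them, and ring B bears a hydroxyl at C4' and a prenyl group at C3'. C2 (S) is the only stereocentre, so no relative configuration has to be controlled, but it is benzylic and β to the C4 carbonyl through O1, so base can open ring C by retro-oxa-Michael reaction to the chalcone, and reclosure has no facial preference. The two trisubstituted alkenes each sit ortho to a phenol; acid closes them to 2,2-dimethylchromans, and hydrogenation or electrophilic oxidants attack them. The difficulty is regiochemistry on ring A, where C6 and C8 are both activated and direct C-prenylation gives O-, C6-, C8- and poly-alkylated mixtures, together with the need to place the prenyl groups without the basic or acidic conditions that endanger C2 and the alkenes. The strategy rests on the fact that each prenylated carbon is ortho to a phenolic oxygen, C6 next to C5–O and C3' next to C4'–O. Because the second ortho carbon of O5 is the ring-fusion carbon C4a, which is already substituted, an allyl unit handed over from O5 can only arrive at C6, and one handed over from O4' arrives at C3' (equivalent to C5').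

## Retrosynthetic reasoning

10 to 9 (O7–Si). The free O7–H is traced back to a triisopropylsilyl ether. The silyl group is kept to the end because buffered fluoride removes it without the acid that would cyclise the ortho-prenylphenols and without hydrogenolysis that would reduce the alkenes. Before that point it keeps O7 out of both the etherification and the rearrangement.

9 to 6 (C6–C1'' and C3'–C1'''). The two bonds from the ring carbons to the benzylic CH2 of each prenyl chain are cut, and each five-carbon unit is returned to the neighbouring oxygen with allylic transposition, which gives the bis(1,1-dimethylallyl) ether 6. These are the only skeletal bonds that 1 lacks, and any cut in ring A or ring C would discard the ring system and the stereocentre that 1 supplies. Delivery is from O5 and not from O7, because O7 has two free ortho carbons (C6 and C8) and O5 has one. The gain is regiochemistry fixed by the substrate, both C–C bonds in one operation, and no acid or base. The forward reaction must carry out two [3,3] shifts, passing through 7 or 8, without ionising the tertiary ethers and without disturbing C2.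

6 to 5 (functional-group change). No skeletal bond is cut; the two vinyl groups are traced back to ethynyl groups. A tertiary allylic aryl ether cannot be made cleanly by substitution on an allylic electrophile, which sends the phenoxide to the primary terminus or to ring carbon. In the propargylic series the tertiary carbon is the only electrophilic site, so the constitution of the ether is settled before the alkene exists. The forward step must stop at the alkene and leave the C4 ketone and the benzylic C2–O1 bond alone.

5 to 2 and 3 (O4'–C and O5–C). Both ether bonds are cut at once, which gives the diphenol 2 and two equivalents of the tertiary propargylic alcohol 3, activated in the flask as ester 4. The forward reaction must alkylate an ordinary phenol and the hydrogen-bonded O5 with a tertiary electrophile. It must do so quickly, since this is the one stage where a base meets the flavanone.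

2 to 1 (O7–Si). The silyl ether is cut to give 1. O7 is para to the C4 carbonyl and is the most acidic hydroxyl, while O5 is locked in a hydrogen bond, so one equivalent of a bulky silylating agent should select O7. The stereocentre comes with 1.

## Alternatives that were turned down

Alternative 1: Disconnection at O1–C8a.
- Forward key step: the open-chain alcohol A2 already has the S-configured carbinol at C2, C4 masked as a 1,3-dithiane and bromine on the future C8a. CuI (monovalent copper), a phenanthroline ligand and Cs2CO3 would join the alkoxide oxygen to the aryl carbon in an intramolecular Ullmann-type etherification, giving dithioketal A1.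
- For it: C2 would come from an asymmetric reduction or aldol and not from a natural sample. With C4 masked there is no β-aryloxy ketone present during the basic closure, so ring opening is impossible at that stage; on this point it is safer than the chosen route. Both prenyl positions are fixed in the fragments, and the route is convergent.
- Against it: the ring A fragment is a pentasubstituted bromoarene, so the C6/C8 problem is only moved into an arene synthesis. The bromide is electron-rich and flanked by a quaternary carbon, a poor partner for copper. Hot carbonate can fragment the β-hydroxy dithiane. After closure, unmasking the dithiane needs thiophilic electrophiles or oxidants that also attack the prenyl alkenes, and three methoxymethyl ethers need acid, which closes ortho-prenylphenols to chromans.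
- Comparison: well over ten steps against five. The chosen route depends on the optical purity of 1 and on base control in one step, but it ends without acid or oxidant.

Alternative 2: Disconnection at C2–C3.
- Forward key step: diazoketone A4 loses N2 on Rh2(PTTL)4 (dirhodium tetrakis[N-phthaloyl-tert-leucinate], divalent rhodium, the enantiomer that gives the S flavanone). The carbenoid inserts into one of the two enantiotopic benzylic C–H bonds of the ortho benzyl ether, giving the tris-silyl flavanone A3.
- For it: ring C and the stereocentre are made in one catalytic step, independent of any chiral-pool sample, which is more than the chosen route can claim. The silyl ethers come off with fluoride.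
- Against it: the ether oxygen is closer to the carbenoid than the C–H bond. Five-membered oxonium ylide formation followed by a 1,2-benzyl shift is the expected competitor of the six-membered insertion. Two electron-rich prenyl alkenes invite cyclopropanation, and the arenes invite cycloaddition. Acceptor-only carbenoids give unreliable enantiocontrol in such insertions. A4 also needs a fully substituted, doubly ortho-flanked benzoic acid derivative.
- Comparison: the risk is spread over chemoselectivity, enantioselectivity and a long fragment synthesis. In the chosen key step the only competing pathway is C–O ionisation.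

Alternative 3: Disconnection at C4a–C5.
- Forward key step: under Mg(OMe)2 the dienolate of the dihydropyranone keto ester A6 attacks its terminal methyl ester through C4a. Ring A forms by a Claisen-type condensation and aromatises by enolisation, giving A5.
- For it: the C6 prenyl group sits on an sp3 carbon of the chain before the arene exists, so the C6/C8 question never arises. On regiochemical certainty this is stronger than any phenol-based approach. The C5 and C7 hydroxyls appear unprotected.
- Against it: A6 is a poly-carbonyl compound with several acidic sites, open to O-acylation and alternative aldol closures. Its 2-aryl-dihydropyranone is a β-aryloxy enone, and alkoxide base can open it and racemise C2. The nucleophilic carbon must attack next to a branched, prenylated carbon. A6 needs its own asymmetric synthesis, and the last methoxymethyl ether needs acid.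
- Comparison: many more steps and a key step under base. The chosen route makes its two bonds thermally on a ring system that already exists.

Key step: step 4

## Route

Step 1
Reactants: 1 (2S)-naringenin
Product: 2 (2S)-5-hydroxy-2-(4-hydroxyphenyl)-7-(triisopropylsilyloxy)chroman-4-one
Conditions: TIPSCl (1.05 equiv), imidazole, DMF, −10 → 0 °C
Reagents that add atoms: triisopropylsilyl chloride, CC(C)[Si](Cl)(C(C)C)C(C)C
Why: Site-selective O-silylation of a phenol: O7 is para to the C4 carbonyl and the most acidic hydroxyl, O5 is tied up in a hydrogen bond to C4=O, and the bulky silyl chloride in slight excess should stop after one silylation. Imidazole is too weak a base to open ring C, so C2 is untouched.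

Step 2
Reactants: 2 (2S)-5-hydroxy-2-(4-hydroxyphenyl)-7-(triisopropylsilyloxy)chroman-4-one; 3 2-methylbut-3-yn-2-ol
Product: 5 (2S)-5-(2-methylbut-3-yn-2-yloxy)-2-[4-(2-methylbut-3-yn-2-yloxy)phenyl]-7-(triisopropylsilyloxy)chroman-4-one, via 2-methylbut-3-yn-2-yl trifluoroacetate 4 (not isolated)
Conditions: 3 (2.6 equiv), (CF3CO)2O (2.6 equiv), DBU (3.0 equiv), MeCN, −5 °C; then added to 2, DBU (2.4 equiv), CuCl2·2H2O (1 mol %), MeCN, −5 → 0 °C
Reagents that add atoms: 2-methylbut-3-yn-2-ol (second equivalent of 3 which supplies the second ether group), CC(C)(O)C#C
Why: Copper-catalysed propargylic etherification of phenols with a tertiary propargylic ester: the copper acetylide of 4 loses trifluoroacetate and a phenoxide adds at the tertiary carbon, so each ether is tertiary by construction; two equivalents of 4 are consumed, the first at the free O4' and the second at the hydrogen-bonded O5, which DBU is strong enough to deprotonate. Each ether formed ties up one equivalent of base as its trifluoroacetate salt, so the medium is close to neutral at the end and the exposure of C2 to free amidine is short and cold.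

Step 3
Reactants: 5 (2S)-5-(2-methylbut-3-yn-2-yloxy)-2-[4-(2-methylbut-3-yn-2-yloxy)phenyl]-7-(triisopropylsilyloxy)chroman-4-one
Product: 6 (2S)-5-(2-methylbut-3-en-2-yloxy)-2-[4-(2-methylbut-3-en-2-yloxy)phenyl]-7-(triisopropylsilyloxy)chroman-4-one
Conditions: H2 (1 atm), Pd/CaCO3 poisoned with Pb(OAc)2 (Lindlar catalyst), quinoline, EtOAc, 20 °C, stopped after 2 equiv H2
Reagents that add atoms: none
Why: Lindlar semihydrogenation: the terminal alkynes bind the poisoned palladium surface far better than the vinyl groups formed, so reduction should stop at the bis-alkene. The aryl ketone, the silyl ether and the benzylic C2–O1 bond are inert under these conditions.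

Step 4
Reactants: 6 (2S)-5-(2-methylbut-3-en-2-yloxy)-2-[4-(2-methylbut-3-en-2-yloxy)phenyl]-7-(triisopropylsilyloxy)chroman-4-one
Product: 9 (2S)-5-hydroxy-2-[4-hydroxy-3-(3-methylbut-2-en-1-yl)phenyl]-6-(3-methylbut-2-en-1-yl)-7-(triisopropylsilyloxy)chroman-4-one, via ring A mono-rearranged 6-prenyl 4'-ether 7 (not isolated), via ring B mono-rearranged 3'-prenyl 5-ether 8 (not isolated)
Conditions: o-xylene (degassed, 0.02 M), 125 °C, Ar, silanised glassware
Reagents that add atoms: none
Why: This is the thermal aromatic Claisen rearrangement of aryl 1,1-dimethylallyl ethers to ortho-prenylphenols, run twice in one flask: in each ether the O–C(CH3)2 bond breaks while the terminal CH2 bonds to the ortho carbon in a concerted suprafacial [3,3] shift through a chair-like six-membered transition state, and the cyclohexadienone formed enolises to the phenol. The allylic inversion turns each tertiary ether into a linear prenyl group, so C6–C1'' and C3'–C1''' are the bonds made. No ring is closed and no stereocentre is created, so only site selectivity and chemoselectivity matter. On ring A the ortho carbons of O5 are C4a and C6, and C4a is substituted, so the shift can only deliver to C6; reaching C8 would need a Cope shift of the dienone, which cannot compete with enolisation because C6 carries a hydrogen. On ring B, C3' and C5' are equivalent by rotation about the C2–C1' bond, so a single product results. The geminal methyl groups and the relief of crowding next to the C4 carbonyl lower the barrier enough for 125 °C, and the absence of acid, Lewis acid or base keeps the tertiary C–O bonds from ionising, the new ortho-prenylphenols from closing to chromans, and ring C from opening at C2. The two shifts are independent, so 7 and 8 both lead to 9, and the O7 silyl ether has no allyl unit to transfer.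

Step 5
Reactants: 9 (2S)-5-hydroxy-2-[4-hydroxy-3-(3-methylbut-2-en-1-yl)phenyl]-6-(3-methylbut-2-en-1-yl)-7-(triisopropylsilyloxy)chroman-4-one
Product: 10 (2S)-5,7-dihydroxy-2-[4-hydroxy-3-(3-methylbut-2-en-1-yl)phenyl]-6-(3-methylbut-2-en-1-yl)chroman-4-one
Conditions: Bu4NF (1.1 equiv), AcOH (1.5 equiv), THF, 0 °C
Reagents that add atoms: none
Why: Fluoride-mediated cleavage of an aryl silyl ether: the O7 phenoxide is a good leaving group from silicon, so the bulky silyl group should leave at 0 °C. Acetic acid keeps the medium from turning basic, so ring C does not open and C2 is retained; the prenyl groups do not react with buffered fluoride.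

## Compound list

1 | (2S)-naringenin, (2S)-5,7-dihydroxy-2-(4-hydroxyphenyl)chroman-4-one | O=C1C[C@@H](c2ccc(O)cc2)Oc2cc(O)cc(O)c12 | starting material
2 | (2S)-5-hydroxy-2-(4-hydroxyphenyl)-7-(triisopropylsilyloxy)chroman-4-one | O=C1C[C@@H](c2ccc(O)cc2)Oc2cc(O[Si](C(C)C)(C(C)C)C(C)C)cc(O)c12 | intermediate
3 | 2-methylbut-3-yn-2-ol | CC(C)(O)C#C | starting material
4 | 2-methylbut-3-yn-2-yl trifluoroacetate | C#CC(C)(C)OC(=O)C(F)(F)F | intermediate (not isolated)
5 | (2S)-5-(2-methylbut-3-yn-2-yloxy)-2-[4-(2-methylbut-3-yn-2-yloxy)phenyl]-7-(triisopropylsilyloxy)chroman-4-one | C#CC(C)(C)Oc1ccc([C@@H]2CC(=O)c3c(OC(C)(C)C#C)cc(O[Si](C(C)C)(C(C)C)C(C)C)cc3O2)cc1 | intermediate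
6 | (2S)-5-(2-methylbut-3-en-2-yloxy)-2-[4-(2-methylbut-3-en-2-yloxy)phenyl]-7-(triisopropylsilyloxy)chroman-4-one | C=CC(C)(C)Oc1ccc([C@@H]2CC(=O)c3c(OC(C)(C)C=C)cc(O[Si](C(C)C)(C(C)C)C(C)C)cc3O2)cc1 | intermediate
7 | (2S)-5-hydroxy-6-(3-methylbut-2-en-1-yl)-2-[4-(2-methylbut-3-en-2-yloxy)phenyl]-7-(triisopropylsilyloxy)chroman-4-one | C=CC(C)(C)Oc1ccc([C@@H]2CC(=O)c3c(cc(O[Si](C(C)C)(C(C)C)C(C)C)c(CC=C(C)C)c3O)O2)cc1 | intermediate (not isolated)
8 | (2S)-2-[4-hydroxy-3-(3-methylbut-2-en-1-yl)phenyl]-5-(2-methylbut-3-en-2-yloxy)-7-(triisopropylsilyloxy)chroman-4-one | CC(C)=CCc1cc([C@@H]2CC(=O)c3c(OC(C)(C)C=C)cc(O[Si](C(C)C)(C(C)C)C(C)C)cc3O2)ccc1O | intermediate (not isolated)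
9 | (2S)-5-hydroxy-2-[4-hydroxy-3-(3-methylbut-2-en-1-yl)phenyl]-6-(3-methylbut-2-en-1-yl)-7-(triisopropylsilyloxy)chroman-4-one | CC(C)=CCc1cc([C@@H]2CC(=O)c3c(cc(O[Si](C(C)C)(C(C)C)C(C)C)c(CC=C(C)C)c3O)O2)ccc1O | intermediate
10 | (2S)-5,7-dihydroxy-2-[4-hydroxy-3-(3-methylbut-2-en-1-yl)phenyl]-6-(3-methylbut-2-en-1-yl)chroman-4-one | CC(C)=CCc1cc([C@@H]2CC(=O)c3c(cc(O)c(CC=C(C)C)c3O)O2)ccc1O | target

## Step count and least certain steps

Total step count: 5. Longest linear sequence: 5 steps, from 1 to 10. Steps 3 and 5 are regarded as routine.

**Step 4 (key step).** What may go wrong: heterolysis of the crowded tertiary allylic C–O bond at O5 in competition with the concerted shift, which would strip the allyl unit or return it without positional control. Slow cyclisation of the new ortho-prenylphenols by traces of acid and incomplete conversion of the slower ether are further possibilities.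

Fallback (from 2, back to 9): the migrating group on ring A is changed to plain allyl, which cannot ionise, and the two methyl groups are added afterwards. One equivalent of 4 under the conditions of step 2 should etherify only the unchelated O4' of 2, giving (2S)-5-hydroxy-2-[4-(2-methylbut-3-yn-2-yloxy)phenyl]-7-(triisopropylsilyloxy)chroman-4-one F1. Semihydrogenation as in step 3 gives (2S)-5-hydroxy-2-[4-(2-methylbut-3-en-2-yloxy)phenyl]-7-(triisopropylsilyloxy)chroman-4-one F2. A Mitsunobu reaction with allyl alcohol (PPh3, DIAD, THF), the base-free way to alkylate a chelated C5 hydroxyl, gives (2S)-5-(prop-2-en-1-yloxy)-2-[4-(2-methylbut-3-en-2-yloxy)phenyl]-7-(triisopropylsilyloxy)chroman-4-one F3. Eu(fod)3, tris(6,6,7,7,8,8,8-heptafluoro-2,2-dimethyl-3,5-octanedionato)europium (trivalent europium, 10 mol %), in chlorobenzene at 70 °C, bound between O5 and the C4 carbonyl, promotes the allyl shift from O5 to C6. Heating on to 125 °C completes the ring B shift and gives (2S)-5-hydroxy-2-[4-hydroxy-3-(3-methylbut-2-en-1-yl)phenyl]-6-(prop-2-en-1-yl)-7-(triisopropylsilyloxy)chroman-4-one F4. Cross-metathesis with 2-methylbut-2-ene and RuCl2(=CHPh)(PCy3)(H2IMes) (second-generation Grubbs catalyst) in CH2Cl2 converts the allyl group into prenyl and rejoins the route at 9.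

**Step 2.** What may go wrong: slow etherification of the hydrogen-bonded O5, so that the flavanone stays in contact with amidine base long enough for ring C to open and reclose by retro-oxa-Michael and oxa-Michael reaction, eroding the configuration at C2. Partial loss of the O7 silyl group is a second possibility.

Fallback (from 2, directly to 6): a palladium π-allyl etherification under neutral conditions replaces both the copper step and the hydrogenation. 2-Methylbut-3-en-2-ol is converted with n-BuLi and Boc2O into tert-butyl 2-methylbut-3-en-2-yl carbonate F5. Pd(PPh3)4 (zerovalent palladium, 5 mol %) in THF at 0 °C ionises two equivalents of F5 with loss of CO2. The tert-butoxide released deprotonates each phenol, and the phenoxide attacks the more substituted allyl terminus, giving the two 1,1-dimethylallyl ethers of 6. The branched ether is the kinetic product and can drift to the linear prenyl ether on long contact with the catalyst. This is why the method is the fallback and not the first choice; the reaction would be stopped early and mono-ether recycled. If only O5 resists, the fallback described under step 4 also applies, since it needs no tertiary ether at O5.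

**Step 1.** What may go wrong: insufficient discrimination between O7 and O4', and over-silylation.

Fallback (from 1, back to 2): O7 is singled out by selective deacylation instead of selective silylation. Ac2O in pyridine gives (2S)-5,7-diacetoxy-2-(4-acetoxyphenyl)chroman-4-one F6. Thiophenol and imidazole in N-methylpyrrolidone at 0 °C remove the acetate from the most acidic oxygen, giving (2S)-5-acetoxy-2-(4-acetoxyphenyl)-7-hydroxychroman-4-one F7. TIPSCl and imidazole give (2S)-5-acetoxy-2-(4-acetoxyphenyl)-7-(triisopropylsilyloxy)chroman-4-one F8. NH4OAc in aqueous methanol at 20 °C hydrolyses the two aryl acetates under neutral conditions and returns 2.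

## Further compounds

F1 | step 4 | (2S)-5-hydroxy-2-[4-(2-methylbut-3-yn-2-yloxy)phenyl]-7-(triisopropylsilyloxy)chroman-4-one | C#CC(C)(C)Oc1ccc([C@@H]2CC(=O)c3c(O)cc(O[Si](C(C)C)(C(C)C)C(C)C)cc3O2)cc1
F2 | step 4 | (2S)-5-hydroxy-2-[4-(2-methylbut-3-en-2-yloxy)phenyl]-7-(triisopropylsilyloxy)chroman-4-one | C=CC(C)(C)Oc1ccc([C@@H]2CC(=O)c3c(O)cc(O[Si](C(C)C)(C(C)C)C(C)C)cc3O2)cc1
F3 | step 4 | (2S)-5-(prop-2-en-1-yloxy)-2-[4-(2-methylbut-3-en-2-yloxy)phenyl]-7-(triisopropylsilyloxy)chroman-4-one | C=CC(C)(C)Oc1ccc([C@@H]2CC(=O)c3c(OCC=C)cc(O[Si](C(C)C)(C(C)C)C(C)C)cc3O2)cc1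
F4 | step 4 | (2S)-5-hydroxy-2-[4-hydroxy-3-(3-methylbut-2-en-1-yl)phenyl]-6-(prop-2-en-1-yl)-7-(triisopropylsilyloxy)chroman-4-one | CC(C)=CCc1cc([C@@H]2CC(=O)c3c(cc(O[Si](C(C)C)(C(C)C)C(C)C)c(CC=C)c3O)O2)ccc1O
F5 | step 2 | tert-butyl 2-methylbut-3-en-2-yl carbonate | C=CC(C)(C)OC(=O)OC(C)(C)C
F6 | step 1 | (2S)-5,7-diacetoxy-2-(4-acetoxyphenyl)chroman-4-one | CC(=O)Oc1ccc([C@@H]2CC(=O)c3c(OC(C)=O)cc(OC(C)=O)cc3O2)cc1
F7 | step 1 | (2S)-5-acetoxy-2-(4-acetoxyphenyl)-7-hydroxychroman-4-one | CC(=O)Oc1ccc([C@@H]2CC(=O)c3c(OC(C)=O)cc(O)cc3O2)cc1
F8 | step 1 | (2S)-5-acetoxy-2-(4-acetoxyphenyl)-7-(triisopropylsilyloxy)chroman-4-one | CC(=O)Oc1ccc([C@@H]2CC(=O)c3c(OC(C)=O)cc(O[Si](C(C)C)(C(C)C)C(C)C)cc3O2)cc1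
A1 | alternative 1 | (2S)-5,7,4'-tris(methoxymethoxy)-6,3'-diprenylflavanone 4-(propane-1,3-diyl dithioketal) | CC(C)=CCc1cc([C@@H]2CC3(SCCCS3)c3c(cc(OCOC)c(CC=C(C)C)c3OCOC)O2)ccc1OCOC
A2 | alternative 1 | (1S)-2-{2-[6-bromo-2,4-bis(methoxymethoxy)-3-(3-methylbut-2-en-1-yl)phenyl]-1,3-dithian-2-yl}-1-[4-(methoxymethoxy)-3-(3-methylbut-2-en-1-yl)phenyl]ethan-1-ol | CC(C)=CCc1cc([C@@H](O)CC2(SCCCS2)c2c(Br)cc(OCOC)c(CC=C(C)C)c2OCOC)ccc1OCOC
A3 | alternative 2 | (2S)-5,7,4'-tris(tert-butyldimethylsilyloxy)-6,3'-diprenylflavanone | CC(C)=CCc1cc([C@@H]2CC(=O)c3c(cc(O[Si](C)(C)C(C)(C)C)c(CC=C(C)C)c3O[Si](C)(C)C(C)(C)C)O2)ccc1O[Si](C)(C)C(C)(C)C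
A4 | alternative 2 | 1-[2,4-bis(tert-butyldimethylsilyloxy)-6-{[4-(tert-butyldimethylsilyloxy)-3-(3-methylbut-2-en-1-yl)phenyl]methoxy}-3-(3-methylbut-2-en-1-yl)phenyl]-2-diazoethan-1-one | [N-]=[N+]=CC(=O)c1c(OCc2ccc(O[Si](C)(C)C(C)(C)C)c(CC=C(C)C)c2)cc(O[Si](C)(C)C(C)(C)C)c(CC=C(C)C)c1O[Si](C)(C)C(C)(C)C
A5 | alternative 3 | (2S)-5,7-dihydroxy-4'-(methoxymethoxy)-6,3'-diprenylflavanone | CC(C)=CCc1cc([C@@H]2CC(=O)c3c(cc(O)c(CC=C(C)C)c3O)O2)ccc1OCOC
A6 | alternative 3 | methyl 4-{(2S)-2-[4-(methoxymethoxy)-3-(3-methylbut-2-en-1-yl)phenyl]-4-oxo-3,4-dihydro-2H-pyran-6-yl}-2-(3-methylbut-2-en-1-yl)-3-oxobutanoate | COC(=O)C(CC=C(C)C)C(=O)CC1=CC(=O)C[C@@H](c2ccc(OCOC)c(CC=C(C)C)c2)O1
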